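## The problem

Atom labels used throughout: ring A (six-membered) is C1–C2=C3–C4–C5–C6 and ring B (seven-membered) is C6–C7–C8–C9–C10–C11–C1. C1 and C6 are the ring-fusion carbons, C3 carries a methyl group, C4 the isovanillate, C7 a methyl and a hydroxyl group, and C11 two methyl groups.

Target 18 is the isovanillate of a cis-fused bicyclo[5.4.0]undecene diol, so a synthesis must join a cyclohexene to a cycloheptane across C1–C6 with both ring-fusion hydrogens on one face. There are four stereocentres: C1 and C6 at the fusion, the allylic ester carbon C4 and the tertiary carbinol C7. C1 and C6 are adjacent and can be set together. Once the fusion is cis, the folded bicycle has a convex and a concave face, and this can direct both the addition of methyl to a C7 ketone and the approach of an oxygen nucleophile to C4. The absolute configuration has no obvious chiral-pool source and must come from one asymmetric step. The quaternary carbon C11 makes C1 neopentyl, which hinders bond formation at C1 but also shields C2 in any allyl cation spanning C2–C3–C4. The secondary allylic ester ionises or eliminates under acid and is cleaved by base, the C7 alcohol can dehydrate or attack C4 across the ring, and the free phenol is a competing nucleophile. Organometallic steps therefore have to come before the ester, and the end game has to be mild. The enabling feature is that the C4 oxygen is allylic and sits next to the methyl-bearing carbon C3 of the C2=C3 alkene. This is the pattern left when a chloro(methyl)cyclopropane fused across C2 and C4 of a cyclopentene opens to a 2-methylcyclohexenyl cation, with C3 as the inserted carbon and the carboxylic acid as the trap.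

## Retrosynthesis

**18 ⇒ 17.** The phenol and the C7 hydroxyl are unmasked last. Two silyl ethers (tert-butyldimethylsilyl on the phenol, triethylsilyl on C7) fall together with fluoride, so the protection costs one closing step and touches no stereocentre.

**17 ⇒ 13 + 16.** The ester C4–O bond is cut together with a contraction of ring A: C3 is taken out of the ring and C2 is reconnected to C4, giving the chloro(methyl)cyclopropane 13 and the protected acid 16. Cutting only the ester bond would leave a secondary allylic alcohol to be made stereoselectively beside a tertiary one, and would leave ring A and the position of its alkene unsolved. In 13, ring A is a cyclopentane with no alkene and no allylic oxygen, and the two partners are of similar size. The forward reaction must use the endo chloride, capture the cation at C4 and not at C2, and deliver the acid to the convex face.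

**16 ⇒ 14.** The acid partner is isovanillic acid 14 with its phenol silylated, so that only the carboxyl group competes for the cation.

**13 ⇒ 11 + 12.** The cyclopropane bonds C2–C3 and C3–C4 are cut, which leads to cyclopentene 11 and the carbene precursor 1,1-dichloroethane 12. This removes two stereocentres and the halide. The forward addition must come from the convex face and give chlorine over the five-membered ring.

**11 ⇒ 10 ⇒ 9.** Removing the silyl group and cutting the C7–CH3 bond gives the cis-fused ketone 9. The ketone is wanted in any case, since it is the activating group for building the five-membered ring. The methyl addition must occur anti to C5 on the neighbouring stereocentre C6.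

**9 ⇒ 8.** Cutting C5–C6 and reconnecting C2 to C6 turns the cyclopentene into vinylcyclopropane 8. Against a direct cyclopentene annulation or a conjugate addition followed by alkylation and metathesis, this route is short, gives the cis fusion by construction, and fixes the alkene on the C1 side through the choice of which cyclopropane bond breaks.

**8 ⇒ 4 + 7 (7 ⇒ 5 + 6).** The cyclopropane bonds C1–C2 and C2–C6 are cut, giving 4,4-dimethylcyclohept-2-en-1-one 4 and an allyl ylide. Using the chiral sulfonium salt 7, made from the limonene-derived sulfide 5 and allyl bromide 6, makes this the one step that sets absolute configuration (C1, and with it C6). It must add 1,4 at the hindered C1.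

**4 ⇒ 3 ⇒ 1 + 2.** Enone 4 is the one-carbon homologue of commercial 4,4-dimethylcyclohex-2-en-1-one 1. Its carbonyl carbon becomes C7, its alkene C6=C1 and its quaternary carbon C11. Carbon C8 is inserted on the saturated side from ethyl diazoacetate 2 via β-keto ester 3.

## Roads not taken

**Alternative 1: aromatic annulation, then dearomatisation.** The cut is at C1–C11 and C6–C7 with ring A as an arene. In polyphosphoric acid the tertiary cation from 5-methylhex-4-enoic acid A2 would alkylate 2-methylanisole A1 para to the methoxy group, and the acid would then acylate the neighbouring position to close ring B, giving benzosuberone A3.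
- Merits: one operation from two commodity compounds delivers the whole bicyclic carbon skeleton with the C3 methyl and the C4 oxygen in place. In steps to the skeleton it is clearly shorter than the chosen plan.
- Weak points: A3 is flat and achiral, so all four stereocentres must be made after a Birch-type reduction that has a benzylic C7 oxygen next to it. The cis fusion would then rest on protonations or a hydrogenation with no strong bias. The acylation must occur meta to the methoxy group, and the absolute configuration would need a late resolution.
- Comparison: the chosen plan is longer to the skeleton, but one asymmetric step fixes C1 and C6, these then relay to C7 and C4, and the ester arrives with ring A.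

**Alternative 2: transannular allylation of an eleven-membered ring.** The cut is the ring-fusion bond C1–C6. Pd(PPh3)4 would ionise the C1 acetate of macrocycle A4 to an allyl complex over C1–C3, and the fluoride-released enolate carbon C6 would attack C1 across the ring, closing both rings and giving ketone A5.
- Merits: two rings and the fusion stereochemistry from one bond, with the C2=C3 alkene and a C7 ketone placed correctly. As a ring-forming event it is more convergent than anything in the chosen plan.
- Weak points: A4 needs a medium-ring closure with a regiodefined enol silane and allylic acetate. The attack has to occur at the neopentyl C1. Enantiocontrol by a ligand in a transannular process is uncertain. A5 also lacks the C4 oxygen, so an allylic oxidation would have to choose C4 over the C1 hydrogen and the C3 methyl, and choose one face.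
- Comparison: the chosen plan forms its rings one at a time, but it installs the C4–O bond in the same step that creates ring A and needs no late oxidation.

**Alternative 3: oxyallyl cation plus 2-methylfuran.** The cut is at C6–C7 and C10–C11. The 1,1-dimethyl-2-oxyallyl cation from 3-bromo-3-methylbutan-2-one A6 (Et3N, CF3CH2OH) would add across 2-methylfuran A7 to give the oxygen-bridged cycloheptenone A8.
- Merits: ring B with both quaternary carbons, including the C7 methyl and oxygen, in one step from cheap reagents. For ring B this is better than the chosen plan, which needs a homologation and a later methyl addition.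
- Weak points: the adduct is racemic and depends on head-to-tail regiochemistry. The oxygen bridge must be cleaved at C10 only and the C8=C9 alkene removed. Ring A, with the cis fusion, the C2=C3 alkene, the C3 methyl and the C4 stereocentre, would still have to be annulated onto the C1 ketone, which is several further steps with weak stereocontrol.
- Comparison: the chosen plan spends more steps on ring B but obtains ring A, the C4 oxygen and the ester in one controlled event.

Key step: step 10

Assumption: the facial sense in which sulfonium salt 7 attacks enone 4 is set by sulfide 5; whichever enantiomer of the sulfide delivers 8 as drawn is used in step 3 (each is available from the corresponding limonene enantiomer).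

## Route

Step 1
Reactants: 1 4,4-dimethylcyclohex-2-en-1-one; 2 ethyl diazoacetate
Product: 3 ethyl 5,5-dimethyl-2-oxocyclohept-3-ene-1-carboxylate (racemic at the enolisable C1 of the ester)
Conditions: BF3·OEt2, CH2Cl2, 0 °C to rt
Reagents that add atoms: none
Why: Lewis-acid-promoted diazoacetate homologation (Tiffeneau–Demjanov-type ring expansion): the diazo carbon adds to the activated carbonyl and the saturated α-carbon migrates in preference to the vinylic one, so the enone is kept and the inserted carbon carries the ester. The gem-dimethyl group disfavours attack at the β-carbon, and the β-keto ester product does not react further.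

Step 2
Reactants: 3 ethyl 5,5-dimethyl-2-oxocyclohept-3-ene-1-carboxylate
Product: 4 4,4-dimethylcyclohept-2-en-1-one
Conditions: 6 M HCl, AcOH, 100 °C
Reagents that add atoms: none
Why: Acid hydrolysis and decarboxylation of a β-keto ester (ketonic cleavage) gives the conjugated cycloheptenone; no stereocentre is involved.

Step 3
Reactants: 5 4,7,7-trimethyl-6-thiabicyclo[3.2.1]octane (isothiocineole); 6 allyl bromide
Product: 7 4,7,7-trimethyl-6-(prop-2-en-1-yl)-6-thiabicyclo[3.2.1]octan-6-ium trifluoromethanesulfonate (allyl on the sulfur face turned away from the C2–C4 bridge)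
Conditions: LiOSO2CF3, CH2Cl2, H2O, rt
Reagents that add atoms: lithium trifluoromethanesulfonate [Li+].[O-]S(=O)(=O)C(F)(F)F
Why: S-Alkylation of the sulfide with anion exchange to the non-nucleophilic triflate. The more exposed sulfur lone pair should react, so one sulfonium diastereomer is expected.

Step 4
Reactants: 4 4,4-dimethylcyclohept-2-en-1-one; 7 S-allyl isothiocineolium triflate (enantiomer chosen for the drawn configuration of 8)
Product: 8 (1R,7S,8S)-8-ethenyl-6,6-dimethylbicyclo[5.1.0]octan-2-one (vinyl exo, trans to both ring bonds)
Conditions: KOC(CH3)3, THF, -78 °C to -20 °C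
Reagents that add atoms: none
Why: Sulfonium-ylide cyclopropanation (Michael-initiated ring closure of Corey–Chaykovsky type): the allylide adds to C1 of the enone and the enolate carbon C6 displaces the sulfide at the ylide carbon, which necessarily gives the cis-fused bicycle. The configuration at C1, and with it C6, is set by the chiral sulfonium framework, as in known chiral allylide cyclopropanations of enones. The configuration at the vinyl-bearing carbon is lost in step 5, and sulfide 5 is recovered.

Step 5
Reactants: 8 (1R,7S,8S)-8-ethenyl-6,6-dimethylbicyclo[5.1.0]octan-2-one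
Product: 9 (3aR,8aS)-8,8-dimethyl-3,3a,6,7,8,8a-hexahydroazulen-4(5H)-one (cis-fused; alkene C2=C4 next to C1)
Conditions: flash vacuum pyrolysis, 550 °C, 0.1 mbar, quartz tube conditioned with PbCO3
Reagents that add atoms: none
Why: Thermal vinylcyclopropane–cyclopentene rearrangement: the cyclopropane bond between C6 and the vinyl-bearing carbon, weakened by both the carbonyl and the vinyl group, breaks, and C6 rebonds to the vinyl terminus, so the alkene ends on the C1 side and the new CH2 (C5) on C6. C1 is untouched, and closure on the face the cyclopropane occupied gives the cis fusion. Retro-ene side paths are closed because neither C7 nor C11 carries hydrogen.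

Step 6
Reactants: 9 (3aR,8aS)-8,8-dimethyl-3,3a,6,7,8,8a-hexahydroazulen-4(5H)-one
Product: 10 (3aR,4S,8aS)-4,8,8-trimethyl-3,3a,4,5,6,7,8,8a-octahydroazulen-4-ol (hydroxyl trans to H6)
Conditions: MeMgBr, CeCl3, THF, -78 °C, then H2O
Reagents that add atoms: methylmagnesium bromide C[Mg]Br
Why: Organocerium 1,2-addition (Imamoto conditions) avoids enolisation of the epimerisable C6. Methyl should enter from the convex face of the cis-fused bicycle, anti to C5 on the adjacent stereocentre, which places the C7 hydroxyl trans to H6 as in the target.

Step 7
Reactants: 10 (3aR,4S,8aS)-4,8,8-trimethyl-3,3a,4,5,6,7,8,8a-octahydroazulen-4-ol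
Product: 11 triethyl{[(3aR,4S,8aS)-4,8,8-trimethyl-3,3a,4,5,6,7,8,8a-octahydroazulen-4-yl]oxy}silane
Conditions: Et3SiOSO2CF3, 2,6-lutidine, CH2Cl2, -78 °C to 0 °C
Reagents that add atoms: triethylsilyl trifluoromethanesulfonate CC[Si](CC)(CC)OS(=O)(=O)C(F)(F)F
Why: Silylation of a hindered tertiary alcohol with a silyl triflate and a hindered base. The ether keeps the C7 oxygen from capturing the cation in step 10.

Step 8
Reactants: 11 triethylsilyl ether of 10; 12 1,1-dichloroethane
Product: 13 (1R,1aR,2aR,3S,7aR,7bS)-1-chloro-1,3,7,7-tetramethyl-3-[(triethylsilyl)oxy]decahydro-1H-cyclopropa[a]azulene (cyclopropane on the face of H1 and H6; chlorine endo over the five-membered ring; methyl exo)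
Conditions: n-BuLi, Et2O, -40 °C
Reagents that add atoms: none
Why: Chloro(methyl)carbenoid [2+1] cycloaddition: lithiation of 12 and α-elimination give the carbenoid, which adds stereospecifically to the cyclopentene from the convex face, syn to the ring-fusion hydrogens. The endo-chloro, exo-methyl isomer is the one needed and should be favoured by the usual syn preference of the halogen; any exo-chloro isomer is carried along and removed after step 10.

Step 9
Reactants: 14 isovanillic acid (3-hydroxy-4-methoxybenzoic acid)
Product: 16 3-[(tert-butyldimethylsilyl)oxy]-4-methoxybenzoic acid, via tert-butyldimethylsilyl 3-(tert-butyldimethylsilyloxy)-4-methoxybenzoate 15 (not isolated)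
Conditions: TBSCl, imidazole, DMF, rt; then AcOH, THF, H2O, rt
Reagents that add atoms: tert-butyldimethylsilyl chloride CC(C)(C)[Si](C)(C)Cl
Why: Exhaustive silylation of phenol and acid, then selective hydrolysis of the labile silyl ester; the aryl silyl ether survives the mild aqueous acid.

Step 10
Reactants: 13 chloro(methyl)cyclopropane tricycle; 16 3-[(tert-butyldimethylsilyl)oxy]-4-methoxybenzoic acid
Product: 17 (2R,4aS,9S,9aR)-3,5,5,9-tetramethyl-9-[(triethylsilyl)oxy]-2,4a,5,6,7,8,9,9a-octahydro-1H-benzo[7]annulen-2-yl 3-[(tert-butyldimethylsilyl)oxy]-4-methoxybenzoate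
Conditions: AgBF4, 2,6-di-tert-butyl-4-methylpyridine, CH2Cl2, 0 °C to rt, dark
Reagents that add atoms: none
Why: Silver-assisted ionisation of the endo C3–Cl bond is concerted with disrotatory cleavage of the C2–C4 cyclopropane bond (cyclopropyl-to-allyl cation electrocyclic opening); the closest known type is the silver-promoted ring expansion of halocyclopropanes fused to five-membered rings with carboxylate capture. Only the chloride lying over the five-membered ring can open, because the ring bonds C2–C1 and C4–C5 are cis to it and must turn inward to give the cis allyl cation that a six-membered ring can hold. Ring A is thus formed by ring enlargement from five to six members through this two-electron electrocyclic opening, not by a new ring-closing bond, and the C2=C3 alkene with its methyl on C3 appears at the same time. Acid 16 then adds to the C2–C3–C4 cation at C4, the terminus next to the C5 methylene, because C2 is screened by C1 and the adjacent quaternary C11; this forms the ester C–O bond. The new stereocentre C4 is controlled by the cis ring fusion: ring B with its silyloxy and gem-dimethyl groups covers the concave face, so the acid enters on the convex face, cis to H1 and H6, as the target requires. The hindered pyridine takes up HBF4 so that both silyl ethers and the new allylic ester survive, and the silyl group on the C7 oxygen blocks transannular ether formation.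

Step 11
Reactants: 17 bis-silyl ether of the target
Product: 18 (2R,4aS,9S,9aR)-9-hydroxy-3,5,5,9-tetramethyl-2,4a,5,6,7,8,9,9a-octahydro-1H-benzo[7]annulen-2-yl 3-hydroxy-4-methoxybenzoate
Conditions: Bu4NF, AcOH, THF, 0 °C to rt
Reagents that add atoms: none
Why: Fluoride cleavage of the aryl and the tertiary silyl ether, buffered with acetic acid so that no free phenoxide or alkoxide attacks the allylic ester; no stereocentre is touched.

## Compound list

1 | 4,4-dimethylcyclohex-2-en-1-one | CC1(C)CCC(=O)C=C1 | starting material
2 | ethyl diazoacetate | CCOC(=O)C=[N+]=[N-] | starting material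
3 | ethyl 5,5-dimethyl-2-oxocyclohept-3-ene-1-carboxylate | CCOC(=O)C1CCC(C)(C)C=CC1=O | intermediate
4 | 4,4-dimethylcyclohept-2-en-1-one | CC1(C)CCCC(=O)C=C1 | intermediate
5 | 4,7,7-trimethyl-6-thiabicyclo[3.2.1]octane (isothiocineole; one enantiomer, though 5 and its salt 7 are drawn without stereodescriptors) | CC1CCC2CC1SC2(C)C | starting material
6 | allyl bromide | C=CCBr | starting material
7 | 4,7,7-trimethyl-6-(prop-2-en-1-yl)-6-thiabicyclo[3.2.1]octan-6-ium trifluoromethanesulfonate | CC1CCC2CC1[S+](CC=C)C2(C)C.[O-]S(=O)(=O)C(F)(F)F | intermediate
8 | (1R,7S,8S)-8-ethenyl-6,6-dimethylbicyclo[5.1.0]octan-2-one | O=C1CCCC(C)(C)[C@H]2[C@H](C=C)[C@@H]12 | intermediate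
9 | (3aR,8aS)-8,8-dimethyl-3,3a,6,7,8,8a-hexahydroazulen-4(5H)-one | O=C1CCCC(C)(C)[C@H]2C=CC[C@@H]12 | intermediate
10 | (3aR,4S,8aS)-4,8,8-trimethyl-3,3a,4,5,6,7,8,8a-octahydroazulen-4-ol | C[C@]1(O)CCCC(C)(C)[C@H]2C=CC[C@@H]12 | intermediate
11 | triethyl{[(3aR,4S,8aS)-4,8,8-trimethyl-3,3a,4,5,6,7,8,8a-octahydroazulen-4-yl]oxy}silane | C[C@]1(O[Si](CC)(CC)CC)CCCC(C)(C)[C@H]2C=CC[C@@H]12 | intermediate
12 | 1,1-dichloroethane | CC(Cl)Cl | starting material
13 | (1R,1aR,2aR,3S,7aR,7bS)-1-chloro-1,3,7,7-tetramethyl-3-[(triethylsilyl)oxy]decahydro-1H-cyclopropa[a]azulene (endo chloride, exo methyl) | C[C@]1(O[Si](CC)(CC)CC)CCCC(C)(C)[C@H]2[C@H]3[C@@H](C[C@@H]12)[C@@]3(C)Cl | intermediate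
14 | isovanillic acid (3-hydroxy-4-methoxybenzoic acid) | COc1ccc(C(=O)O)cc1O | starting material
15 | tert-butyldimethylsilyl 3-[(tert-butyldimethylsilyl)oxy]-4-methoxybenzoate | COc1ccc(C(=O)O[Si](C)(C)C(C)(C)C)cc1O[Si](C)(C)C(C)(C)C | intermediate
16 | 3-[(tert-butyldimethylsilyl)oxy]-4-methoxybenzoic acid | COc1ccc(C(=O)O)cc1O[Si](C)(C)C(C)(C)C | intermediate
17 | (2R,4aS,9S,9aR)-3,5,5,9-tetramethyl-9-[(triethylsilyl)oxy]-2,4a,5,6,7,8,9,9a-octahydro-1H-benzo[7]annulen-2-yl 3-[(tert-butyldimethylsilyl)oxy]-4-methoxybenzoate | COc1ccc(C(=O)O[C@@H]2C[C@@H]3[C@H](C=C2C)C(C)(C)CCC[C@]3(C)O[Si](CC)(CC)CC)cc1O[Si](C)(C)C(C)(C)C | intermediate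
18 | (2R,4aS,9S,9aR)-9-hydroxy-3,5,5,9-tetramethyl-2,4a,5,6,7,8,9,9a-octahydro-1H-benzo[7]annulen-2-yl 3-hydroxy-4-methoxybenzoate | COc1ccc(C(=O)O[C@@H]2C[C@@H]3[C@H](C=C2C)C(C)(C)CCC[C@]3(C)O)cc1O | target

## Step count and least certain steps

Total: 11 steps. Longest linear sequence: 9 steps (steps 1, 2, 4, 5, 6, 7, 8, 10 and 11, from 1 to 18); steps 3 and 9 are one-step side branches.

**Step 10 (key step).** The ring-expanded cation may lose a proton to give a diene instead of being captured. Capture may be unselective between C4 and C2 or between the two faces. The silyl ether oxygen on C7 may take part, with loss of the silyl group and transannular ether formation. Fallback from 13 to 17: the opening is run with water as a small nucleophile in large excess (AgBF4, 2,6-lutidine, aqueous acetone) to give the allylic alcohol (2R,4aS,9S,9aR)-3,5,5,9-tetramethyl-9-[(triethylsilyl)oxy]-2,4a,5,6,7,8,9,9a-octahydro-1H-benzo[7]annulen-2-ol F1. F1 is then acylated with 16 under Yamaguchi conditions (2,4,6-trichlorobenzoyl chloride, Et3N, DMAP), which rejoins the route at 17. This separates the ring expansion from the esterification at the cost of one step.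

**Step 4.** Because C1 is neopentyl, the ylide may add to the carbonyl group instead (vinyl epoxide formation) or not react, and facial discrimination by the chiral sulfonium salt on this cyclic enone may be insufficient. Fallback from 4 to 9, which also bypasses step 5:
- [Rh(cod)Cl]2 (cod = cycloocta-1,5-diene) with BINAP and aqueous KOH catalyses asymmetric 1,4-addition of the (Z)-alkenylboronate tert-butyldimethyl{[(2Z)-3-(4,4,5,5-tetramethyl-1,3,2-dioxaborolan-2-yl)prop-2-en-1-yl]oxy}silane F2 to 4. F2 is made in one step by trans-hydroboration of the silyl ether of propargyl alcohol with pinacolborane. The product is (3R)-3-[(1Z)-3-{[tert-butyl(dimethyl)silyl]oxy}prop-1-en-1-yl]-4,4-dimethylcycloheptan-1-one F3.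
- Ph3PBr2 converts the silyl ether directly into the allylic bromide (3R)-3-[(1Z)-3-bromoprop-1-en-1-yl]-4,4-dimethylcycloheptan-1-one F4.
- KOC(CH3)3 in THF closes the five-membered ring by intramolecular alkylation of the C6 enolate on the face that carries the side chain, giving cis-fused 9.

**Step 5.** At the pyrolysis temperature the cis fusion may be lost through closure on the other face or enolisation. The other cyclopropane bond at the vinyl-bearing carbon may cleave and give the regioisomeric cyclopentene, and fragmentation is possible. Fallback from 8 to 9: a stepwise ionic opening and reclosure. Me3SiI with (Me3Si)2NH in CH2Cl2 at low temperature opens the activated cyclopropane to the silyl enol ether allylic iodide trimethyl({(3S)-3-[(1Z)-3-iodoprop-1-en-1-yl]-4,4-dimethylcyclohept-1-en-1-yl}oxy)silane F5, whose allylic isomers interconvert. Bu4NF then releases the enolate, which alkylates at C6 to give 9 with the cis fusion under kinetic control.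

**Step 8.** The lithium carbenoid may decompose by hydrogen shift to vinyl chloride faster than it adds to a hindered, valuable alkene. Chlorine may end up exo in a large share of the product, which is then inert in step 10. The endo chloride may ionise early on silica. Fallback from 11 to 17:
- Dibromocarbene (CHBr3, KOC(CH3)3, pentane, -20 °C) gives (1aR,2aR,3S,7aR,7bS)-1,1-dibromo-3,7,7-trimethyl-3-[(triethylsilyl)oxy]decahydro-1H-cyclopropa[a]azulene F6, which always has one endo bromide.
- Silver-promoted opening of F6 with 16 under the step 10 conditions gives the 2-bromoallylic ester (2R,4aR,9S,9aR)-3-bromo-5,5,9-trimethyl-9-[(triethylsilyl)oxy]-2,4a,5,6,7,8,9,9a-octahydro-1H-benzo[7]annulen-2-yl 3-[(tert-butyldimethylsilyl)oxy]-4-methoxybenzoate F7.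
- Negishi coupling of F7 with MeZnCl and Pd[P(t-Bu)3]2 at rt installs the C3 methyl group and gives 17. Fast oxidative addition of zerovalent palladium into the vinyl C–Br bond at room temperature should outrun ionisation of the allylic ester.

**Step 6.** Methyl may add with poor facial selectivity or from the concave face, and C6 may epimerise through enolisation.

## Further compounds

F1 | step 10 | (2R,4aS,9S,9aR)-3,5,5,9-tetramethyl-9-[(triethylsilyl)oxy]-2,4a,5,6,7,8,9,9a-octahydro-1H-benzo[7]annulen-2-ol | O[C@@H]1C[C@@H]2[C@H](C=C1C)C(C)(C)CCC[C@]2(C)O[Si](CC)(CC)CC
F2 | step 4 | tert-butyldimethyl{[(2Z)-3-(4,4,5,5-tetramethyl-1,3,2-dioxaborolan-2-yl)prop-2-en-1-yl]oxy}silane | CC(C)(C)[Si](C)(C)OC/C=C\B1OC(C)(C)C(C)(C)O1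
F3 | step 4 | (3R)-3-[(1Z)-3-{[tert-butyl(dimethyl)silyl]oxy}prop-1-en-1-yl]-4,4-dimethylcycloheptan-1-one | O=C1CCCC(C)(C)[C@@H](/C=C\CO[Si](C)(C)C(C)(C)C)C1
F4 | step 4 | (3R)-3-[(1Z)-3-bromoprop-1-en-1-yl]-4,4-dimethylcycloheptan-1-one | O=C1CCCC(C)(C)[C@@H](/C=C\CBr)C1
F5 | step 5 | trimethyl({(3S)-3-[(1Z)-3-iodoprop-1-en-1-yl]-4,4-dimethylcyclohept-1-en-1-yl}oxy)silane | C[Si](C)(C)OC1=C[C@H](/C=C\CI)C(C)(C)CCC1
F6 | step 8 | (1aR,2aR,3S,7aR,7bS)-1,1-dibromo-3,7,7-trimethyl-3-[(triethylsilyl)oxy]decahydro-1H-cyclopropa[a]azulene | C[C@]1(O[Si](CC)(CC)CC)CCCC(C)(C)[C@H]2[C@H]3[C@@H](C[C@@H]12)C3(Br)Br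
F7 | step 8 | (2R,4aR,9S,9aR)-3-bromo-5,5,9-trimethyl-9-[(triethylsilyl)oxy]-2,4a,5,6,7,8,9,9a-octahydro-1H-benzo[7]annulen-2-yl 3-[(tert-butyldimethylsilyl)oxy]-4-methoxybenzoate | COc1ccc(C(=O)O[C@@H]2C[C@@H]3[C@H](C=C2Br)C(C)(C)CCC[C@]3(C)O[Si](CC)(CC)CC)cc1O[Si](C)(C)C(C)(C)C
A1 | alternative 1 | 2-methylanisole | COc1ccccc1C
A2 | alternative 1 | 5-methylhex-4-enoic acid | CC(C)=CCCC(=O)O
A3 | alternative 1 | 3-methoxy-2,9,9-trimethyl-6,7,8,9-tetrahydro-5H-benzo[7]annulen-5-one | COc1cc2c(cc1C)C(C)(C)CCCC2=O
A4 | alternative 2 | 3,11,11-trimethyl-7-[(trimethylsilyl)oxy]cycloundeca-2,6-dien-1-yl acetate | CC(=O)OC1C=C(C)CCC=C(O[Si](C)(C)C)CCCC1(C)C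
A5 | alternative 2 | (4aR,9aS)-2,9,9-trimethyl-3,4,4a,6,7,8,9,9a-octahydro-5H-benzo[7]annulen-5-one | C1C[C@@H]2[C@H](C=C1C)C(C)(C)CCCC2=O
A6 | alternative 3 | 3-bromo-3-methylbutan-2-one | CC(=O)C(C)(C)Br
A7 | alternative 3 | 2-methylfuran | Cc1ccco1
A8 | alternative 3 | (1R,5R)-1,4,4-trimethyl-8-oxabicyclo[3.2.1]oct-6-en-3-one | C[C@@]12C=C[C@@H](O1)C(C)(C)C(=O)C2
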